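The whole plan depends on cutting both bonds to the C8' carbonyl. This is the only side-chain carbon that lies between two sp2 carbons: C7' of the trisubstituted C6'=C7' alkene, and C9' of the C9'=C10' alkene that carries the C11' carbinol. A single palladium-catalysed three-component coupling joins an (E)-alkenyl iodide, carbon monoxide and an (E)-alkenylstannane. It makes C7'–C8' and C8'–C9', keeps both geometries and closes no ring. The iodide partner already holds the 4-methylbenzofuran-3(2H)-one (benzene ring A, furanone ring B), the (E)-C2'=C3' alkene and C2 of ring B. C2 is locked as a silyl ketal because the free hemiketal racemises by ring opening. Only desilylation follows.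

Key step: step 13

Assumption: the C2 hemiketal holds its configuration only in aprotic, base-free media, because its alkoxide equilibrates with the achiral 2-hydroxyaryl 1,2-diketone; C2 is therefore made racemic, locked as the silyl ketal, sorted, and unmasked in the last step.
Locants: O1, C2, C3 (ketone) and C3a–C7a in the bicycle; C1' (on C2) to C11' (carbinol carbon) in the chain. The same spatial arrangement at C2 is (S) in the silyl ketals and (R) in the free hemiketal, because OSi outranks O1 whereas OH does not.

Step 1
Reactants: 1 ethyl acetoacetate; 2 1-bromobut-2-yne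
Product: 3 ethyl 3-oxooct-6-ynoate
Conditions: NaH, THF, 0 °C; n-BuLi, 0 °C; 2, 0 °C to rt; aq HCl
Reagents that add atoms: none
Why: γ-Alkylation of the acetoacetate dianion (SN2): the carbanion formed last, at the terminal carbon, is the more reactive one, so the primary propargylic bromide is displaced there only and the C4'–C5' bond is made without a later decarboxylation.

Step 2
Reactants: 3 ethyl 3-oxooct-6-ynoate
Product: 4 ethyl (Z)-3-(diethoxyphosphoryloxy)oct-2-en-6-ynoate
Conditions: NaH, Et2O, 0 °C; ClP(O)(OEt)2, 0 °C to rt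
Reagents that add atoms: diethyl chlorophosphate, CCOP(=O)(Cl)OCC
Why: Enol phosphate formation: the sodium enolate of the β-keto ester is chelated in a U shape, so O-phosphorylation places the phosphate cis to the ester and gives the Z isomer.

Step 3
Reactants: 4 ethyl (Z)-3-(diethoxyphosphoryloxy)oct-2-en-6-ynoate
Product: 5 ethyl (E)-3-methyloct-2-en-6-ynoate
Conditions: Me2CuLi (MeLi, CuI), Et2O, −78 to −45 °C; aq NH4Cl
Reagents that add atoms: lithium dimethylcuprate, [Li+].C[Cu-]C
Why: Cuprate coupling of a β-phosphoryloxy acrylate (addition–elimination with retention at low temperature) exchanges phosphate for methyl, so methyl ends cis to the ester and the future C2'=C3' alkene is E by construction; the internal alkyne is not carbocuprated under these conditions.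

Step 4
Reactants: 5 ethyl (E)-3-methyloct-2-en-6-ynoate
Product: 6 (E)-3-methyloct-2-en-6-yn-1-ol
Conditions: i-Bu2AlH (2.2 equiv), CH2Cl2, −78 to 0 °C; aq potassium sodium tartrate
Reagents that add atoms: none
Why: 1,2-Reduction of an α,β-unsaturated ester by two hydride transfers from i-Bu2AlH gives the allylic alcohol without touching the alkyne or the alkene geometry.

Step 5
Reactants: 6 (E)-3-methyloct-2-en-6-yn-1-ol
Product: 8 (2E,6E)-7-iodo-3-methylocta-2,6-dien-1-ol, via alkenylzirconocene chloride 7 (not isolated)
Conditions: Cp2Zr(H)Cl (3 equiv), THF, rt to 40 °C, dark; I2, THF, −78 to 0 °C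
Reagents that add atoms: iodine, II
Why: Hydrozirconation–iodinolysis: the first equivalent turns the hydroxyl into its zirconium alkoxide, Zr–H then adds syn across the alkyne, excess reagent and mild warming let the metal settle on the less hindered methyl-bearing C7', and I2 cleaves C–Zr with retention, so the iodide is E (iodine trans to C5'); the trisubstituted alkene does not react and any C6' regioisomer is removed by chromatography.

Step 6
Reactants: 8 (2E,6E)-7-iodo-3-methylocta-2,6-dien-1-ol
Product: 9 (2E,6E)-1-bromo-7-iodo-3-methylocta-2,6-diene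
Conditions: CBr4, PPh3, CH2Cl2, −20 to 0 °C
Reagents that add atoms: carbon tetrabromide, BrC(Br)(Br)Br
Why: Appel reaction: the alkoxyphosphonium ion of a primary allylic alcohol is displaced by bromide in SN2 fashion under neutral, cold conditions, which preserves the position and geometry of both alkenes.

Step 7
Reactants: 10 1-(2-hydroxy-6-methylphenyl)ethanone
Product: 12 4-methylbenzofuran-3(2H)-one, via bromoketone 11 (not isolated)
Conditions: CuBr2 (2 equiv), EtOAc/CHCl3, reflux; filter, evaporate; NaOAc, EtOH, reflux
Reagents that add atoms: none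
Why: CuBr2 brominates the enol of the aryl methyl ketone on the side chain rather than on ring A, and the ortho phenol then closes ring B by an intramolecular Williamson etherification (5-exo-tet).

Step 8
Reactants: 12 4-methylbenzofuran-3(2H)-one; 9 (2E,6E)-1-bromo-7-iodo-3-methylocta-2,6-diene
Product: 13 (±)-2-[(2E,6E)-7-iodo-3-methylocta-2,6-dien-1-yl]-4-methylbenzofuran-3(2H)-one
Conditions: 12 (1.5 equiv), LiN(SiMe3)2 (1.5 equiv), THF, −78 °C; 9, −78 to −20 °C
Reagents that add atoms: none
Why: Enolate C-alkylation (SN2): the lithium counter-ion in plain THF and the soft primary allylic bromide direct attack to C2 rather than to the enolate oxygen, the surplus of inexpensive 12 holds back a second alkylation, the alkenyl iodide is inert, and C2 forms racemic, which does not matter because the next step flattens it again.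

Step 9
Reactants: 13 (±)-2-[(2E,6E)-7-iodo-3-methylocta-2,6-dien-1-yl]-4-methylbenzofuran-3(2H)-one
Product: 14 (±)-2-hydroxy-2-[(2E,6E)-7-iodo-3-methylocta-2,6-dien-1-yl]-4-methylbenzofuran-3(2H)-one
Conditions: KN(SiMe3)2, THF, −78 °C; 2-(phenylsulfonyl)-3-phenyloxaziridine, −78 °C; AcOH, −78 °C
Reagents that add atoms: 2-(phenylsulfonyl)-3-phenyloxaziridine, O=S(=O)(N1OC1c1ccccc1)c1ccccc1
Why: Davis oxidation: the tetrasubstituted potassium enolate attacks the oxaziridine oxygen, which touches neither alkene nor the C–I bond; no facial control is attempted because the hemiketal alkoxide formed equilibrates with the achiral phenoxide 1,2-diketone, and the cold AcOH quench returns the closed racemic hemiketal before benzilic-type rearrangement or alkene migration can start.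

Step 10
Reactants: 14 (±)-2-hydroxy-2-[(2E,6E)-7-iodo-3-methylocta-2,6-dien-1-yl]-4-methylbenzofuran-3(2H)-one
Product: 15 (±)-2-(tert-butyldimethylsilyloxy)-2-[(2E,6E)-7-iodo-3-methylocta-2,6-dien-1-yl]-4-methylbenzofuran-3(2H)-one
Conditions: TBSOTf, 2,6-lutidine, CH2Cl2, −78 to 0 °C
Reagents that add atoms: tert-butyldimethylsilyl triflate, CC(C)(C)[Si](C)(C)OS(=O)(=O)C(F)(F)F
Why: Silyl triflate silylation of a tertiary hydroxyl with a hindered weak base: the closed hemiketal is the dominant tautomer and the phenol of the open form is held in a hydrogen bond to the C3 ketone, so silicon ends on the C2 oxygen, and with no O–H left ring B can no longer open, which freezes the configuration of each enantiomer.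

Step 11
Reactants: 15 (±)-2-(tert-butyldimethylsilyloxy)-2-[(2E,6E)-7-iodo-3-methylocta-2,6-dien-1-yl]-4-methylbenzofuran-3(2H)-one
Product: 16 (S)-2-(tert-butyldimethylsilyloxy)-2-[(2E,6E)-7-iodo-3-methylocta-2,6-dien-1-yl]-4-methylbenzofuran-3(2H)-one
Conditions: preparative SFC, amylose tris(3,5-dimethylphenylcarbamate) phase, CO2/i-PrOH
Reagents that add atoms: none
Why: Resolution on a chiral stationary phase: no bond changes, the two frozen antipodes fit the carbamate grooves of the polysaccharide differently and are collected separately, the wanted (S)-antipode is identified by anomalous-dispersion crystallography on the iodide or by circular dichroism, and the (R)-antipode can be returned to racemic 14 with Bu4NF and recycled.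

Step 12
Reactants: 17 2-methylbut-3-yn-2-ol
Product: 18 (E)-2-methyl-4-(tributylstannyl)but-3-en-2-ol
Conditions: Bu3SnH, PdCl2(PPh3)2 (2 mol %), THF, 0 °C to rt
Reagents that add atoms: tributyltin hydride, CCCC[SnH](CCCC)CCCC
Why: Palladium-catalysed hydrostannation: Sn–H adds syn across the terminal alkyne and the bulky tertiary carbinol steers tin to the terminal carbon, which gives the (E)-β-stannane and leaves the hydroxyl free.

Step 13
Reactants: 16 (S)-2-(tert-butyldimethylsilyloxy)-2-[(2E,6E)-7-iodo-3-methylocta-2,6-dien-1-yl]-4-methylbenzofuran-3(2H)-one; 18 (E)-2-methyl-4-(tributylstannyl)but-3-en-2-ol; 19 carbon monoxide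
Product: 20 (S)-2-(tert-butyldimethylsilyloxy)-2-[(2E,6E,9E)-11-hydroxy-3,7,11-trimethyl-8-oxododeca-2,6,9-trien-1-yl]-4-methylbenzofuran-3(2H)-one
Conditions: Pd2(dba)3 (5 mol %), AsPh3 (40 mol %), CO (3 bar), NMP, 35 °C, slow addition of 18
Reagents that add atoms: none
Why: The cycle opens with insertion of a zerovalent palladium–arsine complex into the C7'–I bond of 16 without change of geometry, bound CO then migrates into the Pd–C7' bond to give an acylpalladium iodide, 18 hands over its C9' alkenyl group with retention, and reductive elimination releases 20 and the catalyst. The reaction type is the carbonylative Stille coupling of alkenyl iodides with alkenylstannanes, an established entry to unsymmetrical divinyl ketones. No ring is closed and no stereocentre is made, and the C2 silyl ketal is a spectator with no acidic or ionisable site under these neutral conditions. The selectivity required is CO uptake ahead of direct alkenyl–alkenyl coupling: the methyl group on C7' crowds the alkenylpalladium centre and slows its transmetalation, while CO pressure, the weakly bound AsPh3 and a low standing concentration of 18 favour insertion. Chemoselectivity rests on C7'–I being the only bond open to oxidative addition, and because palladium sits trans to C5' across the E alkene, ring-forming insertion into C2'=C3' is geometrically barred. Both E geometries are brought in by 16 and 18 and are carried over unchanged, so no olefination is needed on the sensitive γ-hydroxy dienone.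

Step 14
Reactants: 20 (S)-2-(tert-butyldimethylsilyloxy)-2-[(2E,6E,9E)-11-hydroxy-3,7,11-trimethyl-8-oxododeca-2,6,9-trien-1-yl]-4-methylbenzofuran-3(2H)-one
Product: 21 (R)-2-hydroxy-2-[(2E,6E,9E)-11-hydroxy-3,7,11-trimethyl-8-oxododeca-2,6,9-trien-1-yl]-4-methylbenzofuran-3(2H)-one
Conditions: HF·pyridine, pyridine, THF, 0 °C; Me3SiOMe quench, evaporate cold
Reagents that add atoms: none
Why: Fluoride-induced desilylation: fluoride attacks silicon, so only the Si–O bond breaks and the C2–O bond is never touched (same arrangement, descriptor changes from S to R), the pyridine buffer spares the tertiary allylic alcohol and the dienone, and the non-aqueous quench avoids any contact of the free hemiketal with base.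

Compound list
1 | ethyl acetoacetate | CCOC(=O)CC(C)=O | starting material
2 | 1-bromobut-2-yne | CC#CCBr | starting material
3 | ethyl 3-oxooct-6-ynoate | CCOC(=O)CC(=O)CCC#CC | intermediate
4 | ethyl (Z)-3-(diethoxyphosphoryloxy)oct-2-en-6-ynoate | CCOC(=O)/C=C(\OP(=O)(OCC)OCC)CCC#CC | intermediate
5 | ethyl (E)-3-methyloct-2-en-6-ynoate | CCOC(=O)/C=C(\C)CCC#CC | intermediate
6 | (E)-3-methyloct-2-en-6-yn-1-ol | OC/C=C(\C)CCC#CC | intermediate
7 | (2E,6E)-alkenylzirconocene chloride, hydroxyl bound as zirconocene chloride alkoxide | C/C(=C\CC/C(C)=C/CO[Zr](Cl)(C1C=CC=C1)C1C=CC=C1)[Zr](Cl)(C1C=CC=C1)C1C=CC=C1 | intermediate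
8 | (2E,6E)-7-iodo-3-methylocta-2,6-dien-1-ol | OC/C=C(\C)CC/C=C(\C)I | intermediate
9 | (2E,6E)-1-bromo-7-iodo-3-methylocta-2,6-diene | BrC/C=C(\C)CC/C=C(\C)I | intermediate
10 | 1-(2-hydroxy-6-methylphenyl)ethanone | CC(=O)c1c(C)cccc1O | starting material
11 | 2-bromo-1-(2-hydroxy-6-methylphenyl)ethanone | O=C(CBr)c1c(C)cccc1O | intermediate
12 | 4-methylbenzofuran-3(2H)-one | Cc1cccc2OCC(=O)c12 | intermediate
13 | (±)-2-[(2E,6E)-7-iodo-3-methylocta-2,6-dien-1-yl]-4-methylbenzofuran-3(2H)-one | C/C(=C\CC1Oc2cccc(C)c2C1=O)CC/C=C(\C)I | intermediate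
14 | (±)-2-hydroxy-2-[(2E,6E)-7-iodo-3-methylocta-2,6-dien-1-yl]-4-methylbenzofuran-3(2H)-one | C/C(=C\CC1(O)Oc2cccc(C)c2C1=O)CC/C=C(\C)I | intermediate
15 | (±)-2-(tert-butyldimethylsilyloxy)-2-[(2E,6E)-7-iodo-3-methylocta-2,6-dien-1-yl]-4-methylbenzofuran-3(2H)-one | C/C(=C\CC1(O[Si](C)(C)C(C)(C)C)Oc2cccc(C)c2C1=O)CC/C=C(\C)I | intermediate
16 | (S)-2-(tert-butyldimethylsilyloxy)-2-[(2E,6E)-7-iodo-3-methylocta-2,6-dien-1-yl]-4-methylbenzofuran-3(2H)-one | C/C(=C\C[C@@]1(O[Si](C)(C)C(C)(C)C)Oc2cccc(C)c2C1=O)CC/C=C(\C)I | intermediate
17 | 2-methylbut-3-yn-2-ol | CC(C)(O)C#C | starting material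
18 | (E)-2-methyl-4-(tributylstannyl)but-3-en-2-ol | CC(C)(O)/C=C/[Sn](CCCC)(CCCC)CCCC | intermediate
19 | carbon monoxide | [C-]#[O+] | starting material
20 | (S)-2-(tert-butyldimethylsilyloxy)-2-[(2E,6E,9E)-11-hydroxy-3,7,11-trimethyl-8-oxododeca-2,6,9-trien-1-yl]-4-methylbenzofuran-3(2H)-one | C/C(=C\C[C@@]1(O[Si](C)(C)C(C)(C)C)Oc2cccc(C)c2C1=O)CC/C=C(\C)C(=O)/C=C/C(C)(C)O | intermediate
21 | (R)-2-hydroxy-2-[(2E,6E,9E)-11-hydroxy-3,7,11-trimethyl-8-oxododeca-2,6,9-trien-1-yl]-4-methylbenzofuran-3(2H)-one | C/C(=C\C[C@@]1(O)Oc2cccc(C)c2C1=O)CC/C=C(\C)C(=O)/C=C/C(C)(C)O | target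

Total step count: 14. Longest linear sequence: 12 (steps 1–6, 8–11, 13, 14).

Steps most likely to fail

1. Step 8. The ambident enolate may be alkylated on oxygen, or proton transfer to unreacted enolate may lead to a second alkylation at C2. The fallback sets out from 10 and 9 and comes back at 13.
   - Ketone 10 is converted with LiN(i-Pr)2 (2.2 equiv, THF, −78 to 0 °C) into its phenoxide–enolate dianion. Its carbon terminus is alkylated by 9 to give (4E,8E)-1-(2-hydroxy-6-methylphenyl)-9-iodo-5-methyldeca-4,8-dien-1-one F1.
   - Renewed double deprotonation with LiN(SiMe3)2 and bromination with N-bromosuccinimide at −78 °C gives the (±)-2-bromo ketone F2. Its phenoxide closes ring B on warming (5-exo-tet) to 13.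
   - The C2–C1' bond is thus made on an acyclic enolate, and ring B is closed only afterwards.

2. Step 13. Transmetalation may overtake CO uptake, so that the two alkenyl groups couple directly, or the catalyst may stall under CO. The fallback sets out from 16 and 18 and comes back at 20; C8' then arrives as an aldehyde carbon.
   - Stannane 18 is lithiated (n-BuLi, 2.1 equiv, THF, −78 °C) and formylated with DMF to (E)-4-hydroxy-4-methylpent-2-enal F3.
   - Nozaki–Hiyama–Kishi coupling of 16 with F3 (CrCl2, catalytic NiCl2, DMF, rt) adds the alkenylchromium species to the aldehyde only and leaves the C3 ketone alone. It gives the bis-allylic alcohol F4 as a mixture of C8' epimers.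
   - MnO2 in CH2Cl2 oxidises C8' and gives 20.

3. Step 14. Enantiopurity may erode by ring–chain tautomerism while the hindered silyl group leaves slowly in a pyridine/pyridinium medium. The fallback sets out from 14 and comes back at 21, using a more labile silyl group and an amine-free release.
   - Compound 14 is silylated with TESOTf and 2,6-lutidine to the (±)-triethylsilyl ketal F5.
   - Separation on the same chiral phase gives the (S)-triethylsilyl ketal F6.
   - Carbonylative coupling with 18 and 19 as in step 13 gives the triethylsilyl-protected dienone F7.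
   - AcOH/THF/H2O at 0 °C solvolyses the silyl ketal, in the weakly acidic range where hemiketal opening is slowest, to give 21.

Further compounds
F1 | step 8 | (4E,8E)-1-(2-hydroxy-6-methylphenyl)-9-iodo-5-methyldeca-4,8-dien-1-one | C/C(=C\CCC(=O)c1c(C)cccc1O)CC/C=C(\C)I
F2 | step 8 | (±)-(4E,8E)-2-bromo-1-(2-hydroxy-6-methylphenyl)-9-iodo-5-methyldeca-4,8-dien-1-one | C/C(=C\CC(Br)C(=O)c1c(C)cccc1O)CC/C=C(\C)I
F3 | step 13 | (E)-4-hydroxy-4-methylpent-2-enal | CC(C)(O)/C=C/C=O
F4 | step 13 | (2S)-2-(tert-butyldimethylsilyloxy)-2-[(2E,6E,9E)-8,11-dihydroxy-3,7,11-trimethyldodeca-2,6,9-trien-1-yl]-4-methylbenzofuran-3(2H)-one, C8' epimers | C/C(=C\C[C@@]1(O[Si](C)(C)C(C)(C)C)Oc2cccc(C)c2C1=O)CC/C=C(\C)C(O)/C=C/C(C)(C)O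
F5 | step 14 | (±)-2-(triethylsilyloxy)-2-[(2E,6E)-7-iodo-3-methylocta-2,6-dien-1-yl]-4-methylbenzofuran-3(2H)-one | C/C(=C\CC1(O[Si](CC)(CC)CC)Oc2cccc(C)c2C1=O)CC/C=C(\C)I
F6 | step 14 | (S)-2-(triethylsilyloxy)-2-[(2E,6E)-7-iodo-3-methylocta-2,6-dien-1-yl]-4-methylbenzofuran-3(2H)-one | C/C(=C\C[C@@]1(O[Si](CC)(CC)CC)Oc2cccc(C)c2C1=O)CC/C=C(\C)I
F7 | step 14 | (S)-2-(triethylsilyloxy)-2-[(2E,6E,9E)-11-hydroxy-3,7,11-trimethyl-8-oxododeca-2,6,9-trien-1-yl]-4-methylbenzofuran-3(2H)-one | C/C(=C\C[C@@]1(O[Si](CC)(CC)CC)Oc2cccc(C)c2C1=O)CC/C=C(\C)C(=O)/C=C/C(C)(C)O
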